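## Retrosynthetic overview

1. The target comes from fluoride release of the C9 hydroxyl. Before that, the O–O unit is introduced by SN2 perhydrolysis (inversion) of the mesylate of a (6R)-allylic alcohol.
2. The (6R)-alcohol comes from a C6 aldehyde and diisopropenylzinc under chiral amino-alcohol catalysis. This forms C6–C7 and sets the only stereocentre.
3. The C1–O(coumarin) bond comes from a Mitsunobu coupling of a Z-allylic alcohol and 4-hydroxy-5-methylcoumarin.
4. The key C3–C4 bond joins a propanal homoenolate equivalent (dioxolane-masked β-carbanion, as a Grignard reagent) to mono-silylated but-2-yne-1,4-diol by alkoxide-directed syn-carbomagnesiation. Two carbons that are both normally acceptor (β) positions are joined, and the same step sets the Z alkene and tells the two CH2O groups apart.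
5. Only the pyranone ring of the coumarin is built, in the first step, on the purchased benzene ring. The dioxolane is a purchased temporary mask.

Assumption: side-chain atoms are called C1 (OCH2), C2=C3, C4, C5, C6 (CH–OOH), C7(=C8H2), C9 (CH2OH on C3) and C10 (CH3 on C7), and all starting materials listed are taken as catalogue chemicals.

## Route

Step 1
Reactants: 1 1-(2-hydroxy-6-methylphenyl)ethan-1-one; 2 diethyl carbonate
Product: 3 4-hydroxy-5-methyl-2H-chromen-2-one
Conditions: NaH (4 equiv), toluene, 110 °C; then 2 M HCl, 0 °C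
Reagents that add atoms: none
Why: Claisen-type C-acylation of the ketone enolate by diethyl carbonate followed by lactonisation of the phenoxide onto the new ester closes the pyranone ring, which is the standard 4-hydroxycoumarin synthesis from 2-hydroxyacetophenones and creates no stereocentre.

Step 2
Reactants: 4 but-2-yne-1,4-diol
Product: 5 4-{[tert-butyl(diphenyl)silyl]oxy}but-2-yn-1-ol
Conditions: TBDPSCl (1 equiv), imidazole (1.2 equiv), 4 (4 equiv), DMF, 0 °C → rt
Reagents that add atoms: tert-butyl(chloro)diphenylsilane, CC(C)(C)[Si](Cl)(c1ccccc1)c1ccccc1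
Why: Statistical monosilylation in which the cheap symmetrical diol is used in fourfold excess so that the bulky silyl chloride reacts essentially once, the surplus diol is washed out with water, and the acid-stable TBDPS group is chosen to outlast the later acetal hydrolysis.

Step 3 (key step)
Reactants: 5 4-{[tert-butyl(diphenyl)silyl]oxy}but-2-yn-1-ol; 6 2-(2-bromoethyl)-1,3-dioxolane
Product: 10 (2Z)-3-({[tert-butyl(diphenyl)silyl]oxy}methyl)-5-(1,3-dioxolan-2-yl)pent-2-en-1-ol, via homoenolate Grignard reagent 7 (not isolated), via bromomagnesium alkoxide 8 (not isolated), via alkenylmagnesium alkoxide 9 (not isolated)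
Conditions: 6, Mg, THF, 25–30 °C (gives 7, 3.5 equiv); add 5, −40 °C; Fe(acac)3 (15 mol %), 1,2-bis(diphenylphosphino)ethane (15 mol %), −40 → 0 °C, 6 h; sat. aq NH4Cl, −20 °C
Reagents that add atoms: none
Why: Proposed new method: 7 is a propanal homoenolate (d3) equivalent whose carbanionic carbon C4 is the normally electrophilic β-carbon of the latent C6 aldehyde, and it is joined to alkyne carbon C3, the β-position of the C1 oxygen terminus that would be the acceptor site of the corresponding ynoate; the magnesium alkoxide 8 binds the low-valent alkyl-iron species formed from Fe(acac)3 and 7 and delivers the alkyl group to the distal alkyne carbon by syn-carboferration, iron-to-magnesium exchange gives 9 and protonation keeps the geometry, so the new chain and H are cis (Z alkene, both CH2O groups cis) and the two oxygens are differentiated because the silyl ether cannot direct; the closest known reaction type is the iron-catalysed alkoxide-directed syn-carbomagnesiation of propargylic alcohols by methyl, simple alkyl and aryl Grignard reagents, the new elements being the acetal-bearing reagent carrying β-hydrogens (diphosphine and low temperature counter β-hydride elimination) and the butynediol monoether substrate.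

Step 4
Reactants: 10 (2Z)-3-({[tert-butyl(diphenyl)silyl]oxy}methyl)-5-(1,3-dioxolan-2-yl)pent-2-en-1-ol; 3 4-hydroxy-5-methyl-2H-chromen-2-one
Product: 11 4-{[(2Z)-3-({[tert-butyl(diphenyl)silyl]oxy}methyl)-5-(1,3-dioxolan-2-yl)pent-2-en-1-yl]oxy}-5-methyl-2H-chromen-2-one
Conditions: PPh3 (1.2 equiv), DIAD (1.2 equiv), THF, 0 °C → rt
Reagents that add atoms: none
Why: Mitsunobu reaction in which the acidic vinylogous carboxylic acid 3 (pKa about 4) attacks the primary allylic oxyphosphonium salt through its 4-oxygen in an SN2 manner, which avoids the C3-allylation seen for allyl halides or π-allyl palladium chemistry and leaves the Z alkene untouched.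

Step 5
Reactants: 11 4-{[(2Z)-3-({[tert-butyl(diphenyl)silyl]oxy}methyl)-5-(1,3-dioxolan-2-yl)pent-2-en-1-yl]oxy}-5-methyl-2H-chromen-2-one
Product: 12 (4Z)-4-({[tert-butyl(diphenyl)silyl]oxy}methyl)-6-[(5-methyl-2-oxo-2H-chromen-4-yl)oxy]hex-4-enal
Conditions: pyridinium p-toluenesulfonate (0.3 equiv), acetone–H2O (9:1), 55 °C
Reagents that add atoms: water, O
Why: Acid-catalysed acetal hydrolysis under pyridinium buffering cleaves the dioxolane of an unhindered aliphatic aldehyde, while the TBDPS ether, the allylic coumarinyl ether and the Z alkene all need stronger acid and stay intact.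

Step 6
Reactants: 12 (4Z)-4-({[tert-butyl(diphenyl)silyl]oxy}methyl)-6-[(5-methyl-2-oxo-2H-chromen-4-yl)oxy]hex-4-enal; 13 prop-1-en-2-ylmagnesium bromide
Product: 16 4-{[(2Z,6R)-3-({[tert-butyl(diphenyl)silyl]oxy}methyl)-6-hydroxy-7-methylocta-2,7-dien-1-yl]oxy}-5-methyl-2H-chromen-2-one, via di(prop-1-en-2-yl)zinc 14 (not isolated), via zinc alkoxide 15 (not isolated)
Conditions: 13 (4 equiv, 0.5 M in THF), ZnCl2 (2 equiv), 0 °C; 1,4-dioxane, filter under Ar, exchange solvent to toluene; (2S)-3-exo-morpholinoisoborneol [(−)-MIB] (10 mol %), −20 °C; add 12; sat. aq NH4Cl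
Reagents that add atoms: none
Why: Amino-alcohol-catalysed alkenylzinc addition (Noyori–Oppolzer type) in which the zinc aminoalkoxide formed from (−)-MIB organises aldehyde and 14 in the usual bimetallic transition state and transfers the isopropenyl group to the Si face of 12, which sets C6 as R, while the coumarin lactone and the silyl ether are inert to organozinc reagents.

Step 7
Reactants: 16 4-{[(2Z,6R)-3-({[tert-butyl(diphenyl)silyl]oxy}methyl)-6-hydroxy-7-methylocta-2,7-dien-1-yl]oxy}-5-methyl-2H-chromen-2-one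
Product: 18 4-{[(2Z,6S)-3-({[tert-butyl(diphenyl)silyl]oxy}methyl)-6-hydroperoxy-7-methylocta-2,7-dien-1-yl]oxy}-5-methyl-2H-chromen-2-one, via allylic mesylate 17 (not isolated)
Conditions: (MeSO2)2O (1.3 equiv), Et3N (2 equiv), THF, −40 °C, 30 min; then cannula into H2O2 (about 3 M in Et2O, 20 equiv), Cs2CO3 (4 equiv), DMF, −20 → 0 °C, dark, 2 h
Reagents that add atoms: hydrogen peroxide, OO
Why: Perhydrolysis of a sulfonate by SN2 displacement, in which chloride-free mesylation keeps the C6–O bond (no allylic chloride that would cause double inversion) and the α-effect nucleophile HOO− then displaces the secondary allylic mesylate with inversion, turning (6R)-17 into (6S)-18, while the large excess of H2O2 suppresses dialkyl peroxide formation and the cold polar aprotic medium disfavours ionisation, SN2′ attack and attack on the coumarin.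

Step 8
Reactants: 18 4-{[(2Z,6S)-3-({[tert-butyl(diphenyl)silyl]oxy}methyl)-6-hydroperoxy-7-methylocta-2,7-dien-1-yl]oxy}-5-methyl-2H-chromen-2-one
Product: 19 4-{[(2Z,6S)-6-hydroperoxy-3-(hydroxymethyl)-7-methylocta-2,7-dien-1-yl]oxy}-5-methyl-2H-chromen-2-one
Conditions: HF·pyridine, pyridine, THF, 0 °C → rt, polyethylene flask, dark
Reagents that add atoms: none
Why: Fluoride-mediated desilylation driven by the strong Si–F bond and run in pyridine-buffered medium, so that neither the acid-sensitive allylic hydroperoxide (Hock cleavage) nor the allylic coumarinyl ether is touched and the C6 configuration and alkene geometry pass unchanged into the target.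

## Compound list

1 | 1-(2-hydroxy-6-methylphenyl)ethan-1-one | CC(=O)c1c(C)cccc1O | starting material
2 | diethyl carbonate | CCOC(=O)OCC | starting material
3 | 4-hydroxy-5-methyl-2H-chromen-2-one | Cc1cccc2oc(=O)cc(O)c12 | intermediate
4 | but-2-yne-1,4-diol | OCC#CCO | starting material
5 | 4-{[tert-butyl(diphenyl)silyl]oxy}but-2-yn-1-ol | OCC#CCO[Si](c1ccccc1)(c1ccccc1)C(C)(C)C | intermediate
6 | 2-(2-bromoethyl)-1,3-dioxolane | BrCCC1OCCO1 | starting material
7 | homoenolate Grignard reagent, [2-(1,3-dioxolan-2-yl)ethyl]magnesium bromide | Br[Mg]CCC1OCCO1 | intermediate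
8 | bromomagnesium alkoxide of 5 | Br[Mg]OCC#CCO[Si](c1ccccc1)(c1ccccc1)C(C)(C)C | intermediate
9 | alkenylmagnesium alkoxide (C2–MgBr cis to the new chain) | Br[Mg]OC/C([Mg]Br)=C(/CCC1OCCO1)CO[Si](c1ccccc1)(c1ccccc1)C(C)(C)C | intermediate
10 | (2Z)-3-({[tert-butyl(diphenyl)silyl]oxy}methyl)-5-(1,3-dioxolan-2-yl)pent-2-en-1-ol | OC/C=C(/CCC1OCCO1)CO[Si](c1ccccc1)(c1ccccc1)C(C)(C)C | intermediate
11 | 4-{[(2Z)-3-({[tert-butyl(diphenyl)silyl]oxy}methyl)-5-(1,3-dioxolan-2-yl)pent-2-en-1-yl]oxy}-5-methyl-2H-chromen-2-one | O1CCOC1CC/C(=C/COc1cc(=O)oc2cccc(C)c12)CO[Si](c1ccccc1)(c1ccccc1)C(C)(C)C | intermediate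
12 | (4Z)-4-({[tert-butyl(diphenyl)silyl]oxy}methyl)-6-[(5-methyl-2-oxo-2H-chromen-4-yl)oxy]hex-4-enal | O=CCC/C(=C/COc1cc(=O)oc2cccc(C)c12)CO[Si](c1ccccc1)(c1ccccc1)C(C)(C)C | intermediate
13 | prop-1-en-2-ylmagnesium bromide | C=C(C)[Mg]Br | starting material
14 | di(prop-1-en-2-yl)zinc | C=C(C)[Zn]C(C)=C | intermediate
15 | zinc alkoxide, (6R)-isopropenylzinc alkoxide of 16 | C=C(C)[C@@H](CC/C(=C/COc1cc(=O)oc2cccc(C)c12)CO[Si](c1ccccc1)(c1ccccc1)C(C)(C)C)O[Zn]C(C)=C | intermediate
16 | 4-{[(2Z,6R)-3-({[tert-butyl(diphenyl)silyl]oxy}methyl)-6-hydroxy-7-methylocta-2,7-dien-1-yl]oxy}-5-methyl-2H-chromen-2-one | C=C(C)[C@@H](CC/C(=C/COc1cc(=O)oc2cccc(C)c12)CO[Si](c1ccccc1)(c1ccccc1)C(C)(C)C)O | intermediate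
17 | allylic mesylate, (6R)-methanesulfonate of 16 | C=C(C)[C@@H](CC/C(=C/COc1cc(=O)oc2cccc(C)c12)CO[Si](c1ccccc1)(c1ccccc1)C(C)(C)C)OS(C)(=O)=O | intermediate
18 | 4-{[(2Z,6S)-3-({[tert-butyl(diphenyl)silyl]oxy}methyl)-6-hydroperoxy-7-methylocta-2,7-dien-1-yl]oxy}-5-methyl-2H-chromen-2-one | C=C(C)[C@H](CC/C(=C/COc1cc(=O)oc2cccc(C)c12)CO[Si](c1ccccc1)(c1ccccc1)C(C)(C)C)OO | intermediate
19 | 4-{[(2Z,6S)-6-hydroperoxy-3-(hydroxymethyl)-7-methylocta-2,7-dien-1-yl]oxy}-5-methyl-2H-chromen-2-one | C=C(C)[C@H](CC/C(=C/COc1cc(=O)oc2cccc(C)c12)CO)OO | target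

## Step count and weak points

Total step count: 8.
Longest linear sequence: 7 steps (4 → 5 → 10 → 11 → 12 → 16 → 18 → 19). Step 1 is the only side branch.

**Step 3 is the most likely to fail.**
- Possible failures are β-hydride elimination of the alkyl-iron species, which gives hydromagnesiation instead of C–C formation, loss of silyloxide to give an allene, and poor conversion next to the bulky CH2OTBDPS group.
- The fallback sets out from 5 and 7 and comes back at 10. It keeps the same homoenolate but turns C3 into an explicit Michael acceptor.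
- Alcohol 5 is oxidised (2,2,6,6-tetramethylpiperidin-1-oxyl cat., PhI(OAc)2, MeCN–H2O) to 4-{[tert-butyl(diphenyl)silyl]oxy}but-2-ynoic acid F1. This is esterified (MeI, K2CO3, DMF) to methyl 4-{[tert-butyl(diphenyl)silyl]oxy}but-2-ynoate F2.
- Reagent 7 is transmetalated with CuBr·SMe2 (THF, −78 °C) to [2-(1,3-dioxolan-2-yl)ethyl]copper F3. This adds syn to F2 at −78 °C to give methyl 2-cuprio-4-{[tert-butyl(diphenyl)silyl]oxy}-3-[2-(1,3-dioxolan-2-yl)ethyl]but-2-enoate F4.
- Quenching at −78 °C (NH4Cl, MeOH) gives methyl (2Z)-4-{[tert-butyl(diphenyl)silyl]oxy}-3-[2-(1,3-dioxolan-2-yl)ethyl]but-2-enoate F5. DIBAL-H (CH2Cl2, −78 °C) then reduces the ester to 10.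

**Step 6 is the second most likely to fail.**
- Possible failures are racemic background addition of the reactive dialkenylzinc, residual magnesium salts or THF, and a Lewis-basic coumarin lowering the ee on a linear aliphatic aldehyde.
- The fallback sets out from 12 and comes back at 16. It sets C6 by ketone reduction instead of C–C addition.
- A Nozaki–Hiyama–Kishi reaction of 12 (2-bromopropene, CrCl2, NiCl2 cat., DMF, rt) gives racemic 4-{[(2Z)-3-({[tert-butyl(diphenyl)silyl]oxy}methyl)-6-hydroxy-7-methylocta-2,7-dien-1-yl]oxy}-5-methyl-2H-chromen-2-one F6.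
- Dess–Martin periodinane oxidises it to 4-{[(2Z)-3-({[tert-butyl(diphenyl)silyl]oxy}methyl)-7-methyl-6-oxoocta-2,7-dien-1-yl]oxy}-5-methyl-2H-chromen-2-one F7.
- Corey–Bakshi–Shibata reduction then gives 16, using (3aS)-1-methyl-3,3-diphenyltetrahydro-1H,3H-pyrrolo[1,2-c][1,3,2]oxazaborole (20 mol %) and catecholborane in toluene at −78 °C, with the isopropenyl group as the large substituent.

**Step 7 is the third most likely to fail.**
- Possible failures are E2 elimination to the diene, SN2′ attack at C8, partial ionisation with loss of ee, and attack of HOO− on the coumarin.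
- The fallback sets out from 12 and comes back at 18. It makes the C–OO bond by an ene reaction instead of a substitution.
- Wittig olefination of 12 (isopropyltriphenylphosphonium iodide, KHMDS, THF, −78 → 0 °C) gives 4-{[(2Z)-3-({[tert-butyl(diphenyl)silyl]oxy}methyl)-7-methylocta-2,6-dien-1-yl]oxy}-5-methyl-2H-chromen-2-one F8.
- A Schenck ene reaction (O2, 5,10,15,20-tetraphenylporphyrin cat., visible light, CH2Cl2, 0 °C) occurs at the electron-rich C6=C7 alkene. It gives racemic 4-{[(2Z)-3-({[tert-butyl(diphenyl)silyl]oxy}methyl)-6-hydroperoxy-7-methylocta-2,7-dien-1-yl]oxy}-5-methyl-2H-chromen-2-one F9.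
- The regioisomer 4-{[(2Z,5E)-3-({[tert-butyl(diphenyl)silyl]oxy}methyl)-7-hydroperoxy-7-methylocta-2,5-dien-1-yl]oxy}-5-methyl-2H-chromen-2-one F10 forms beside it.
- Silica chromatography removes the regioisomer, and preparative chromatography on a polysaccharide chiral phase delivers the (6S)-enantiomer 18.

## Further compounds

F1 | step 3 | 4-{[tert-butyl(diphenyl)silyl]oxy}but-2-ynoic acid | OC(=O)C#CCO[Si](c1ccccc1)(c1ccccc1)C(C)(C)C
F2 | step 3 | methyl 4-{[tert-butyl(diphenyl)silyl]oxy}but-2-ynoate | COC(=O)C#CCO[Si](c1ccccc1)(c1ccccc1)C(C)(C)C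
F3 | step 3 | [2-(1,3-dioxolan-2-yl)ethyl]copper | [Cu]CCC1OCCO1
F4 | step 3 | methyl 2-cuprio-4-{[tert-butyl(diphenyl)silyl]oxy}-3-[2-(1,3-dioxolan-2-yl)ethyl]but-2-enoate | COC(=O)/C([Cu])=C(/CCC1OCCO1)CO[Si](c1ccccc1)(c1ccccc1)C(C)(C)C
F5 | step 3 | methyl (2Z)-4-{[tert-butyl(diphenyl)silyl]oxy}-3-[2-(1,3-dioxolan-2-yl)ethyl]but-2-enoate | COC(=O)/C=C(/CCC1OCCO1)CO[Si](c1ccccc1)(c1ccccc1)C(C)(C)C
F6 | step 6 | racemic 4-{[(2Z)-3-({[tert-butyl(diphenyl)silyl]oxy}methyl)-6-hydroxy-7-methylocta-2,7-dien-1-yl]oxy}-5-methyl-2H-chromen-2-one | C=C(C)C(CC/C(=C/COc1cc(=O)oc2cccc(C)c12)CO[Si](c1ccccc1)(c1ccccc1)C(C)(C)C)O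
F7 | step 6 | 4-{[(2Z)-3-({[tert-butyl(diphenyl)silyl]oxy}methyl)-7-methyl-6-oxoocta-2,7-dien-1-yl]oxy}-5-methyl-2H-chromen-2-one | C=C(C)C(=O)CC/C(=C/COc1cc(=O)oc2cccc(C)c12)CO[Si](c1ccccc1)(c1ccccc1)C(C)(C)C
F8 | step 7 | 4-{[(2Z)-3-({[tert-butyl(diphenyl)silyl]oxy}methyl)-7-methylocta-2,6-dien-1-yl]oxy}-5-methyl-2H-chromen-2-one | CC(C)=CCC/C(=C/COc1cc(=O)oc2cccc(C)c12)CO[Si](c1ccccc1)(c1ccccc1)C(C)(C)C
F9 | step 7 | racemic 4-{[(2Z)-3-({[tert-butyl(diphenyl)silyl]oxy}methyl)-6-hydroperoxy-7-methylocta-2,7-dien-1-yl]oxy}-5-methyl-2H-chromen-2-one | C=C(C)C(CC/C(=C/COc1cc(=O)oc2cccc(C)c12)CO[Si](c1ccccc1)(c1ccccc1)C(C)(C)C)OO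
F10 | step 7 | 4-{[(2Z,5E)-3-({[tert-butyl(diphenyl)silyl]oxy}methyl)-7-hydroperoxy-7-methylocta-2,5-dien-1-yl]oxy}-5-methyl-2H-chromen-2-one | CC(C)(OO)/C=C/C/C(=C/COc1cc(=O)oc2cccc(C)c12)CO[Si](c1ccccc1)(c1ccccc1)C(C)(C)C
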